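## Retrosynthetic overview

1. Ring A, the benzene ring of the benzofuran-3(2H)-one, has its three substituents on neighbouring atoms (O1 on C7a, the C3 carbonyl on C3a, CH3 on C4). The other three atoms (C5, C6, C7) are CH. The plan rests on this contiguous 1,2,3-pattern.
2. Ring A is cut at C7a–C3a and C5–C4. C7a, C7, C6 and C5 come from C3–C6 of 3-hydroxy-2-pyrone, whose lactone bridge leaves as CO2. C3a, C4, the 4-CH3 and C3 come from a but-2-ynoyl ketone.
3. C2 travels as a 1,3-dithiane. C2–C1' is made by alkylating ethyl 1,3-dithiane-2-carboxylate with an 8-silyloxygeranyl bromide, and the ester becomes the ynone through its Weinreb amide.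
4. After the arene is built, C8'–C9' is made by Nozaki–Hiyama–Kishi coupling of the C8' enal with (E)-4-iodo-2-methylbut-3-en-2-ol. Oxidation then gives the cross-conjugated dienone.
5. Ring order: benzene ring first, furanone ring last, when the phenol O closes onto the unmasked C2 carbonyl. C2 forms as a racemate and the (R) form is taken by chiral-phase chromatography.

Key step: step 8

Assumption: the C2 hemiketal can invert only through its ring-opened 1,2-dione, and this is taken to be slow in neutral, base-free media at or below room temperature, so the separated (R)-enantiomer can be handled.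

## Route

Step 1
Reactants: 1 geranyl acetate
Product: 2 (2E,6E)-8-hydroxy-3,7-dimethylocta-2,6-dien-1-yl acetate
Conditions: SeO2 (0.3 equiv), t-BuOOH (2.5 equiv), salicylic acid (0.1 equiv), CH2Cl2, 0 °C to rt, stopped before over-oxidation
Reagents that add atoms: tert-butyl hydroperoxide, CC(C)(C)OO
Why: Riley-type allylic oxidation (ene reaction, then [2,3]-shift) should attack the electron-richer distal alkene at its E-methyl group, giving the (6E)-allylic alcohol while the acetate-deactivated C2–C3 alkene stays untouched.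

Step 2
Reactants: 2 (2E,6E)-8-hydroxy-3,7-dimethylocta-2,6-dien-1-yl acetate
Product: 3 (2E,6E)-8-(tert-butyldimethylsilyloxy)-3,7-dimethylocta-2,6-dien-1-yl acetate
Conditions: TBSCl, imidazole, CH2Cl2, 0 °C to rt
Reagents that add atoms: tert-butyldimethylsilyl chloride, CC(C)(C)[Si](C)(C)Cl
Why: Imidazole-promoted O-silylation of the only free hydroxyl is routine and leaves the acetate alone.

Step 3
Reactants: 3 (2E,6E)-8-(tert-butyldimethylsilyloxy)-3,7-dimethylocta-2,6-dien-1-yl acetate
Product: 4 (2E,6E)-8-(tert-butyldimethylsilyloxy)-3,7-dimethylocta-2,6-dien-1-ol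
Conditions: K2CO3 (0.2 equiv), MeOH, 0 °C to rt
Reagents that add atoms: none
Why: Zemplén-type transesterification removes the acetate under conditions to which a primary TBS ether is inert.

Step 4
Reactants: 4 (2E,6E)-8-(tert-butyldimethylsilyloxy)-3,7-dimethylocta-2,6-dien-1-ol
Product: 5 (2E,6E)-8-bromo-1-(tert-butyldimethylsilyloxy)-2,6-dimethylocta-2,6-diene
Conditions: CBr4, PPh3, CH2Cl2, −20 to 0 °C; used at once
Reagents that add atoms: carbon tetrabromide, BrC(Br)(Br)Br
Why: The Appel reaction brominates a primary allylic alcohol by SN2 under near-neutral conditions, so alkene geometry, allylic position and silyl ether should all be kept.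

Step 5
Reactants: 6 ethyl 1,3-dithiane-2-carboxylate; 5 (2E,6E)-8-bromo-1-(tert-butyldimethylsilyloxy)-2,6-dimethylocta-2,6-diene
Product: 8 ethyl 2-[(2E,6E)-8-(tert-butyldimethylsilyloxy)-3,7-dimethylocta-2,6-dien-1-yl]-1,3-dithiane-2-carboxylate, via sodium enolate 7 (not isolated)
Conditions: NaH, THF–DMF (4:1), 0 °C; then 5, 0 °C to rt
Reagents that add atoms: NaH, [Na+].[H-] (sodium held only in 7)
Why: SN2 C-alkylation of the sulfur- and ester-stabilised carbanion 7, a glyoxylate anion equivalent, with a primary allylic bromide is classical enolate alkylation, and it makes the C2–C1' bond and the quaternary C2.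

Step 6
Reactants: 8 ethyl 2-[(2E,6E)-8-(tert-butyldimethylsilyloxy)-3,7-dimethylocta-2,6-dien-1-yl]-1,3-dithiane-2-carboxylate
Product: 9 2-[(2E,6E)-8-(tert-butyldimethylsilyloxy)-3,7-dimethylocta-2,6-dien-1-yl]-N-methoxy-N-methyl-1,3-dithiane-2-carboxamide
Conditions: MeNH(OMe)·HCl (3 equiv), i-PrMgCl (6 equiv), THF, −20 °C to rt
Reagents that add atoms: N,O-dimethylhydroxylamine hydrochloride, CNOC.Cl
Why: Weinreb amidation of an ester with the magnesium amide works on alpha-branched esters, and here the long C–S bonds and the inductive pull of two sulfur atoms keep the carbonyl accessible and electrophilic.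

Step 7
Reactants: 9 2-[(2E,6E)-8-(tert-butyldimethylsilyloxy)-3,7-dimethylocta-2,6-dien-1-yl]-N-methoxy-N-methyl-1,3-dithiane-2-carboxamide; 10 1-propynylmagnesium bromide
Product: 11 1-{2-[(2E,6E)-8-(tert-butyldimethylsilyloxy)-3,7-dimethylocta-2,6-dien-1-yl]-1,3-dithian-2-yl}but-2-yn-1-one
Conditions: 10 (0.5 M in THF, 1.5 equiv), THF, 0 °C to rt; inverse quench into cold aq. NH4Cl
Reagents that add atoms: none
Why: The Weinreb ketone synthesis stops alkynyl Grignard addition at the ketone stage, and the cold inverse quench keeps the released amine from adding to the new ynone.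

Step 8
Reactants: 11 1-{2-[(2E,6E)-8-(tert-butyldimethylsilyloxy)-3,7-dimethylocta-2,6-dien-1-yl]-1,3-dithian-2-yl}but-2-yn-1-one; 12 3-hydroxy-2H-pyran-2-one
Product: 15 (2-hydroxy-6-methylphenyl){2-[(2E,6E)-8-(tert-butyldimethylsilyloxy)-3,7-dimethylocta-2,6-dien-1-yl]-1,3-dithian-2-yl}methanone, via triethylammonium pyronate 13 (not isolated), via bridged lactone 14 (not isolated)
Conditions: 12 (1.5 equiv), Et3N (0.5 equiv), THF, 25 °C, then 60 °C, Ar
Reagents that add atoms: triethylamine, CCN(CC)CC (held only in 13)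
Why: Et3N turns 12 into the pyronate 13, an oxido-substituted and therefore strongly electron-rich diene, which bonds through pyrone C6 to the methyl-bearing alkyne carbon of 11 (future C5–C4) and through pyrone C3 to the acyl-bearing alkyne carbon (future C7a–C3a), either as a concerted asynchronous normal-demand [4+2] cycloaddition or as its stepwise vinylogous Michael/aldol counterpart. The 2-oxabicyclo[2.2.2]octa-5,7-dien-3-one 14 then loses its O–C(=O) bridge as CO2 in a retro-[4+2] reaction driven by aromatisation, and proton transfer returns the amine. The closest known reaction types are the 2-pyrone/alkyne Diels–Alder benzannulation and the tertiary-amine-catalysed Diels–Alder reaction of 3-hydroxy-2-pyrone with electron-poor pi bonds. The one ring closed is the six-membered carbocycle (ring A), assembled by intermolecular union of a four-carbon and a two-carbon unit rather than by cyclisation of a chain, and 15 gains no stereocentre because the two bridgehead centres of 14 vanish on aromatisation. The step needs the "ortho" regiochemistry (oxygen-bearing carbon next to acyl-bearing carbon), which is secured by pairing the largest HOMO coefficient of the 1-oxido diene (pyrone C6) with the largest LUMO coefficient of the ynone (beta carbon) and is reinforced by Et3NH+ bridging the oxido oxygen and the ynone carbonyl. It also needs chemoselectivity, which the substrate supplies: the two trisubstituted chain alkenes are unactivated, the carbon alpha to the ketone is quaternary and cannot enolise, and silyl ether and dithiane are inert to a tertiary amine at 60 °C.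

Step 9
Reactants: 15 (2-hydroxy-6-methylphenyl){2-[(2E,6E)-8-(tert-butyldimethylsilyloxy)-3,7-dimethylocta-2,6-dien-1-yl]-1,3-dithian-2-yl}methanone
Product: 16 (2-hydroxy-6-methylphenyl){2-[(2E,6E)-8-hydroxy-3,7-dimethylocta-2,6-dien-1-yl]-1,3-dithian-2-yl}methanone
Conditions: HF·pyridine, pyridine, THF, 0 °C to rt
Reagents that add atoms: none
Why: Fluoride-driven desilylation with a buffered acidic fluoride source frees the primary allylic alcohol and avoids basic media that could cleave the acyl–dithiane bond in a retro-Claisen sense.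

Step 10
Reactants: 16 (2-hydroxy-6-methylphenyl){2-[(2E,6E)-8-hydroxy-3,7-dimethylocta-2,6-dien-1-yl]-1,3-dithian-2-yl}methanone
Product: 17 (2E,6E)-8-[2-(2-hydroxy-6-methylbenzoyl)-1,3-dithian-2-yl]-2,6-dimethylocta-2,6-dienal
Conditions: activated MnO2 (15 equiv), CH2Cl2, rt
Reagents that add atoms: none
Why: MnO2 allylic oxidation is selective for the allylic alcohol, keeps the E geometry, and under neutral conditions should spare the thioacetal and the hydrogen-bonded, electron-poor phenol.

Step 11
Reactants: 18 2-methylbut-3-yn-2-ol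
Product: 20 (E)-4-iodo-2-methylbut-3-en-2-ol, via vinylstannane 19 (not isolated)
Conditions: Bu3SnH, PdCl2(PPh3)2 (2 mol %), THF, 0 °C to rt; then I2, 0 °C
Reagents that add atoms: iodine, [I][I]; tributyltin hydride, CCCC[SnH](CCCC)CCCC (tin held only in 19)
Why: Palladium-catalysed syn-hydrostannation places tin on the terminal carbon because the tertiary carbinol blocks the inner one, and tin–iodine exchange proceeds with retention, so the E-iodide should result.

Step 12
Reactants: 17 (2E,6E)-8-[2-(2-hydroxy-6-methylbenzoyl)-1,3-dithian-2-yl]-2,6-dimethylocta-2,6-dienal; 20 (E)-4-iodo-2-methylbut-3-en-2-ol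
Product: 22 (3E,6E,10E)-12-[2-(2-hydroxy-6-methylbenzoyl)-1,3-dithian-2-yl]-2,6,10-trimethyldodeca-3,6,10-triene-2,5-diol (racemic at C5), via alkenylchromium dichloride 21 (not isolated)
Conditions: 20 (2.5 equiv), CrCl2 (6 equiv), NiCl2 (0.05 equiv), degassed DMF, rt
Reagents that add atoms: CrCl2, Cl[Cr]Cl (held only in 21)
Why: In the Nozaki–Hiyama–Kishi coupling the weakly basic alkenylchromium reagent 21 (trivalent chromium) adds 1,2 to aldehydes only, with retention of the E alkene, so it should tolerate the free phenol, the free tertiary alcohol and the very hindered aryl ketone; the new carbinol centre is not controlled and is erased in step 13.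

Step 13
Reactants: 22 (3E,6E,10E)-12-[2-(2-hydroxy-6-methylbenzoyl)-1,3-dithian-2-yl]-2,6,10-trimethyldodeca-3,6,10-triene-2,5-diol
Product: 23 (3E,6E,10E)-2-hydroxy-12-[2-(2-hydroxy-6-methylbenzoyl)-1,3-dithian-2-yl]-2,6,10-trimethyldodeca-3,6,10-trien-5-one
Conditions: activated MnO2 (20 equiv), CH2Cl2, rt
Reagents that add atoms: none
Why: MnO2 oxidation of the doubly allylic secondary alcohol gives the cross-conjugated dienone under neutral conditions, and the tertiary alcohol cannot be oxidised.

Step 14
Reactants: 23 (3E,6E,10E)-2-hydroxy-12-[2-(2-hydroxy-6-methylbenzoyl)-1,3-dithian-2-yl]-2,6,10-trimethyldodeca-3,6,10-trien-5-one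
Product: 25 rac-2-hydroxy-2-[(2E,6E,9E)-11-hydroxy-3,7,11-trimethyl-8-oxododeca-2,6,9-trien-1-yl]-4-methyl-1-benzofuran-3(2H)-one, via open 1,2-dione 24 (not isolated)
Conditions: MeI (20 equiv), CaCO3 (5 equiv), MeCN–H2O (9:1), 40 °C, dark
Reagents that add atoms: water, O
Why: Alkylative thioacetal hydrolysis touches only sulfur, so alkenes, dienone, tertiary alcohol and phenol should survive, and the freed C2 carbonyl of 24 is captured by the ortho phenol in a 5-exo-trig hemiketalisation that closes the furanone ring and creates C2 without facial bias, hence as a racemate.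

Step 15
Reactants: 25 rac-2-hydroxy-2-[(2E,6E,9E)-11-hydroxy-3,7,11-trimethyl-8-oxododeca-2,6,9-trien-1-yl]-4-methyl-1-benzofuran-3(2H)-one
Product: 26 (2R)-2-hydroxy-2-[(2E,6E,9E)-11-hydroxy-3,7,11-trimethyl-8-oxododeca-2,6,9-trien-1-yl]-4-methyl-1-benzofuran-3(2H)-one
Conditions: preparative HPLC on silica-bound amylose tris(3,5-dimethylphenylcarbamate), n-hexane–i-PrOH, 15 °C; fractions evaporated cold, no acid or base additive
Reagents that add atoms: none
Why: Enantioselective chromatography on a polysaccharide carbamate phase is the standard way to part enantiomers of aryl ketone hemiketals; the (R) fraction would be identified by comparing its ECD curve with the computed one, and the (S) fraction could be re-equilibrated through 24 and resubmitted.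

## Compound list

1 | geranyl acetate | CC(=O)OC/C=C(\C)CCC=C(C)C | starting material
2 | (2E,6E)-8-hydroxy-3,7-dimethylocta-2,6-dien-1-yl acetate | CC(=O)OC/C=C(\C)CC/C=C(\C)CO | intermediate
3 | (2E,6E)-8-(tert-butyldimethylsilyloxy)-3,7-dimethylocta-2,6-dien-1-yl acetate | CC(=O)OC/C=C(\C)CC/C=C(\C)CO[Si](C)(C)C(C)(C)C | intermediate
4 | (2E,6E)-8-(tert-butyldimethylsilyloxy)-3,7-dimethylocta-2,6-dien-1-ol | OC/C=C(\C)CC/C=C(\C)CO[Si](C)(C)C(C)(C)C | intermediate
5 | (2E,6E)-8-bromo-1-(tert-butyldimethylsilyloxy)-2,6-dimethylocta-2,6-diene | BrC/C=C(\C)CC/C=C(\C)CO[Si](C)(C)C(C)(C)C | intermediate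
6 | ethyl 1,3-dithiane-2-carboxylate | CCOC(=O)C1SCCCS1 | starting material
7 | sodium enolate of 6 (not isolated) | CCOC([O-])=C1SCCCS1.[Na+] | intermediate
8 | ethyl 2-[(2E,6E)-8-(tert-butyldimethylsilyloxy)-3,7-dimethylocta-2,6-dien-1-yl]-1,3-dithiane-2-carboxylate | CCOC(=O)C1(C/C=C(\C)CC/C=C(\C)CO[Si](C)(C)C(C)(C)C)SCCCS1 | intermediate
9 | Weinreb amide of 8 | CON(C)C(=O)C1(C/C=C(\C)CC/C=C(\C)CO[Si](C)(C)C(C)(C)C)SCCCS1 | intermediate
10 | 1-propynylmagnesium bromide | CC#C[Mg]Br | starting material
11 | 1-{2-[(2E,6E)-8-(tert-butyldimethylsilyloxy)-3,7-dimethylocta-2,6-dien-1-yl]-1,3-dithian-2-yl}but-2-yn-1-one | CC#CC(=O)C1(C/C=C(\C)CC/C=C(\C)CO[Si](C)(C)C(C)(C)C)SCCCS1 | intermediate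
12 | 3-hydroxy-2H-pyran-2-one | O=C1OC=CC=C1O | starting material
13 | triethylammonium 2-oxo-2H-pyran-3-olate (not isolated) | [O-]C1=CC=COC1=O.CC[NH+](CC)CC | intermediate
14 | 5-acyl-4-hydroxy-6-methyl-2-oxabicyclo[2.2.2]octa-5,7-dien-3-one, acyl = the 2-alkyl-1,3-dithiane-2-carbonyl group of 11 (racemic, one enantiomer drawn, not isolated) | O=C1O[C@@H]2C=C[C@@]1(O)C(C(=O)C3(C/C=C(\C)CC/C=C(\C)CO[Si](C)(C)C(C)(C)C)SCCCS3)=C2C | intermediate
15 | (2-hydroxy-6-methylphenyl){2-[(2E,6E)-8-(tert-butyldimethylsilyloxy)-3,7-dimethylocta-2,6-dien-1-yl]-1,3-dithian-2-yl}methanone | Cc1cccc(O)c1C(=O)C1(C/C=C(\C)CC/C=C(\C)CO[Si](C)(C)C(C)(C)C)SCCCS1 | intermediate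
16 | (2-hydroxy-6-methylphenyl){2-[(2E,6E)-8-hydroxy-3,7-dimethylocta-2,6-dien-1-yl]-1,3-dithian-2-yl}methanone | Cc1cccc(O)c1C(=O)C1(C/C=C(\C)CC/C=C(\C)CO)SCCCS1 | intermediate
17 | (2E,6E)-8-[2-(2-hydroxy-6-methylbenzoyl)-1,3-dithian-2-yl]-2,6-dimethylocta-2,6-dienal | Cc1cccc(O)c1C(=O)C1(C/C=C(\C)CC/C=C(\C)C=O)SCCCS1 | intermediate
18 | 2-methylbut-3-yn-2-ol | C#CC(C)(C)O | starting material
19 | (E)-2-methyl-4-(tributylstannyl)but-3-en-2-ol (not isolated) | CCCC[Sn](CCCC)(CCCC)/C=C/C(C)(C)O | intermediate
20 | (E)-4-iodo-2-methylbut-3-en-2-ol | I/C=C/C(C)(C)O | intermediate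
21 | (E)-(3-hydroxy-3-methylbut-1-enyl)chromium dichloride (not isolated) | CC(C)(O)/C=C/[Cr](Cl)Cl | intermediate
22 | (3E,6E,10E)-12-[2-(2-hydroxy-6-methylbenzoyl)-1,3-dithian-2-yl]-2,6,10-trimethyldodeca-3,6,10-triene-2,5-diol (racemic) | Cc1cccc(O)c1C(=O)C1(C/C=C(\C)CC/C=C(\C)C(O)/C=C/C(C)(C)O)SCCCS1 | intermediate
23 | (3E,6E,10E)-2-hydroxy-12-[2-(2-hydroxy-6-methylbenzoyl)-1,3-dithian-2-yl]-2,6,10-trimethyldodeca-3,6,10-trien-5-one | Cc1cccc(O)c1C(=O)C1(C/C=C(\C)CC/C=C(\C)C(=O)/C=C/C(C)(C)O)SCCCS1 | intermediate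
24 | (4E,8E,11E)-13-hydroxy-1-(2-hydroxy-6-methylphenyl)-5,9,13-trimethyltetradeca-4,8,11-triene-1,2,10-trione (not isolated) | Cc1cccc(O)c1C(=O)C(=O)C/C=C(\C)CC/C=C(\C)C(=O)/C=C/C(C)(C)O | intermediate
25 | rac-2-hydroxy-2-[(2E,6E,9E)-11-hydroxy-3,7,11-trimethyl-8-oxododeca-2,6,9-trien-1-yl]-4-methyl-1-benzofuran-3(2H)-one | C/C(=C\CC1(O)Oc2cccc(C)c2C1=O)CC/C=C(\C)C(=O)/C=C/C(C)(C)O | intermediate
26 | (2R)-2-hydroxy-2-[(2E,6E,9E)-11-hydroxy-3,7,11-trimethyl-8-oxododeca-2,6,9-trien-1-yl]-4-methyl-1-benzofuran-3(2H)-one | C/C(=C\C[C@@]1(O)Oc2cccc(C)c2C1=O)CC/C=C(\C)C(=O)/C=C/C(C)(C)O | target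

## Step count and risks

Total step count: 15.
Longest linear sequence: 14 (steps 1–10 and 12–15; step 11 is a one-step side branch).

**Step 8.**
- **Risk:** The cycloaddition may be too slow, because both alkyne carbons are substituted and the acyl group sits on a quaternary carbon. O-attack of the pyronate on the ynone (oxa-Michael addition), amine-induced alkyne-to-allene isomerisation, or erosion of regiocontrol at forcing temperature could then take over.
- **Fallback:** The arene is bought instead of built, and the C3–C2 bond is made by dithiane umpolung.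
  - Setting out from 5, 1,3-dithiane is metalated (n-BuLi, THF, −30 °C) and alkylated with 5 to give the 2-alkyl-1,3-dithiane F1.
  - Commercial 2-hydroxy-6-methylbenzaldehyde is protected (MOMCl, i-Pr2NEt, CH2Cl2) as the MOM ether aldehyde F2.
  - F1 is metalated (n-BuLi, THF, −20 °C) and added to F2 in a Corey–Seebach reaction to give the dithianyl carbinol F3.
  - Swern-type oxidation (DMSO, (CF3CO)2O, Et3N, −78 °C) gives the MOM-protected aryl ketone F4.
  - Catalytic HCl in MeOH removes the MOM and TBS groups together, and the sequence rejoins the route at 16.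

**Step 14.**
- **Risk:** C–S ionisation next to the electron-withdrawing ketone may be sluggish, so the reaction stalls after S-methylation. Prolonged warming would then invite migration of the C2'–C3' double bond into conjugation through the open dione, O-methylation of the phenol, or decay of the dienone.
- **Fallback:** The unmasking is moved forward to a sturdier intermediate and the hemiketal is carried in locked form.
  - Setting out from 17, Hg(ClO4)2 and CaCO3 in THF–H2O at 0 °C give the hemiketal enal F5.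
  - TESOTf and 2,6-lutidine (CH2Cl2, −78 °C) give the C2 triethylsilyl ether F6.
  - Nozaki–Hiyama–Kishi coupling with 20, now without sulfur in the substrate, gives the diol F7.
  - MnO2 gives the silylated dienone F8.
  - HF·pyridine (THF, 0 °C) releases the hemiketal, rejoining the route at 25.

**Step 15.**
- **Risk:** Reversible ring opening of the hemiketal on the column or during evaporation may racemise the separated fractions.
- **Fallback:** The separation is carried out on a derivative that cannot ring-open.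
  - Setting out from 25, TESOTf (2.5 equiv) and 2,6-lutidine give the racemic bis(triethylsilyl) ether F9.
  - Chiral-phase chromatography of this configurationally fixed compound gives the enantiomer with the spatial arrangement of the target, the locked bis(triethylsilyl) ether F10. It is formally 2S, only because OSi outranks the ring oxygen.
  - Cold HF·pyridine in THF, an acidic and base-free release, removes both silyl groups just before use, rejoining the route at 26.

## Further compounds

F1 | step 8 | 2-[(2E,6E)-8-(tert-butyldimethylsilyloxy)-3,7-dimethylocta-2,6-dien-1-yl]-1,3-dithiane | C1(C/C=C(\C)CC/C=C(\C)CO[Si](C)(C)C(C)(C)C)SCCCS1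
F2 | step 8 | 2-(methoxymethoxy)-6-methylbenzaldehyde | COCOc1cccc(C)c1C=O
F3 | step 8 | [2-(methoxymethoxy)-6-methylphenyl]{2-[(2E,6E)-8-(tert-butyldimethylsilyloxy)-3,7-dimethylocta-2,6-dien-1-yl]-1,3-dithian-2-yl}methanol (racemic) | COCOc1cccc(C)c1C(O)C1(C/C=C(\C)CC/C=C(\C)CO[Si](C)(C)C(C)(C)C)SCCCS1
F4 | step 8 | [2-(methoxymethoxy)-6-methylphenyl]{2-[(2E,6E)-8-(tert-butyldimethylsilyloxy)-3,7-dimethylocta-2,6-dien-1-yl]-1,3-dithian-2-yl}methanone | COCOc1cccc(C)c1C(=O)C1(C/C=C(\C)CC/C=C(\C)CO[Si](C)(C)C(C)(C)C)SCCCS1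
F5 | step 14 | rac-(2E,6E)-8-(2-hydroxy-4-methyl-3-oxo-2,3-dihydro-1-benzofuran-2-yl)-2,6-dimethylocta-2,6-dienal | C/C(=C\CC1(O)Oc2cccc(C)c2C1=O)CC/C=C(\C)C=O
F6 | step 14 | rac-(2E,6E)-2,6-dimethyl-8-[4-methyl-3-oxo-2-(triethylsilyloxy)-2,3-dihydro-1-benzofuran-2-yl]octa-2,6-dienal | C/C(=C\CC1(O[Si](CC)(CC)CC)Oc2cccc(C)c2C1=O)CC/C=C(\C)C=O
F7 | step 14 | 2-[(2E,6E,9E)-8,11-dihydroxy-3,7,11-trimethyldodeca-2,6,9-trien-1-yl]-4-methyl-2-(triethylsilyloxy)-1-benzofuran-3(2H)-one (stereoisomer mixture) | C/C(=C\CC1(O[Si](CC)(CC)CC)Oc2cccc(C)c2C1=O)CC/C=C(\C)C(O)/C=C/C(C)(C)O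
F8 | step 14 | rac-2-[(2E,6E,9E)-11-hydroxy-3,7,11-trimethyl-8-oxododeca-2,6,9-trien-1-yl]-4-methyl-2-(triethylsilyloxy)-1-benzofuran-3(2H)-one | C/C(=C\CC1(O[Si](CC)(CC)CC)Oc2cccc(C)c2C1=O)CC/C=C(\C)C(=O)/C=C/C(C)(C)O
F9 | step 15 | rac-4-methyl-2-(triethylsilyloxy)-2-[(2E,6E,9E)-3,7,11-trimethyl-8-oxo-11-(triethylsilyloxy)dodeca-2,6,9-trien-1-yl]-1-benzofuran-3(2H)-one | C/C(=C\CC1(O[Si](CC)(CC)CC)Oc2cccc(C)c2C1=O)CC/C=C(\C)C(=O)/C=C/C(C)(C)O[Si](CC)(CC)CC
F10 | step 15 | (2S)-enantiomer of F9, same spatial arrangement at C2 as 26 | C/C(=C\C[C@@]1(O[Si](CC)(CC)CC)Oc2cccc(C)c2C1=O)CC/C=C(\C)C(=O)/C=C/C(C)(C)O[Si](CC)(CC)CC
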